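## Retrosynthetic overview
1. Waltherione K ⇐ O-methylation of the cis-8-ol ⇐ acid/silane cleavage of only the C5–O bond of a 5,8-epoxy-bridged N-methoxy-4-pyridone. C8–O is kept, and hydride enters anti to O8 to set C5.
2. N-Methoxy-4-pyridone ring ⇐ N1–C8a by addition–elimination of N-methoxyacetamide on a β-bromoenone, then C2–C3 by a Camps-type aldol condensation.
3. Carbocycle and the C8 oxygen ⇐ key step: catalytic enantioselective Diels–Alder reaction of 2-octylfuran with 4-bromo-1-methoxybut-3-yn-2-one. This forms C4a–C5 and C8–C8a, and the furan O becomes O8. Diimide then saturates C6=C7.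
4. Ring order: oxa-bridged carbocycle first, pyridone second, oxygen bridge opened last. No cyclohexanone or 1,3-dione condensation and no quinolone hydrogenation is used.

Assumption: the SMILES reads as (5S,8R), with octyl and 8-OMe cis. The sense of induction in Step 4 must be assigned experimentally; both catalyst antipodes are available.

## Route

**Step 1**
Reactants: 1 furan; 2 1-bromooctane
Product: 3 2-octylfuran
Conditions: n-BuLi, THF, 0 °C → rt; then 2, 0 °C → rt
Reagents that add atoms: 1-bromooctane (2), CCCCCCCCBr
Why: Furan is lithiated selectively at C2 and the 2-furyllithium is alkylated by the primary bromide (heteroaryl lithiation/SN2 alkylation); no stereocentre is formed.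

**Step 2**
Reactants: 4 ethynyltrimethylsilane; 5 N,2-dimethoxy-N-methylacetamide
Product: 6 1-methoxy-4-(trimethylsilyl)but-3-yn-2-one
Conditions: 4, n-BuLi, THF, −78 °C; then 5, −78 → 0 °C; cold aq. citric acid quench
Reagents that add atoms: N,2-dimethoxy-N-methylacetamide (5), COCC(=O)N(C)OC
Why: Weinreb ketone synthesis: the acetylide adds once because the chelated tetrahedral intermediate collapses only on quench, and the TMS cap prevents conjugate addition of the released amine to the ynone.

**Step 3**
Reactants: 6; 7 N-bromosuccinimide
Product: 8 4-bromo-1-methoxybut-3-yn-2-one (used fresh)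
Conditions: NBS, AgNO3 (10 mol %), acetone, rt, dark
Reagents that add atoms: N-bromosuccinimide (7), O=C1CCC(=O)N1Br
Why: Ag(I)-catalysed electrophilic bromodesilylation of an alkynylsilane (via the silver acetylide) gives the 1-bromoalkyne under neutral conditions that leave the α-methoxy ketone untouched.

**Step 4 (key step)**
Reactants: 3 2-octylfuran; 8 4-bromo-1-methoxybut-3-yn-2-one
Product: 9 1-[(1S,4R)-3-bromo-1-octyl-7-oxabicyclo[2.2.1]hepta-2,5-dien-2-yl]-2-methoxyethan-1-one
Conditions: enantiopure o-tolyl-diphenylprolinol oxazaborolidine·Tf2NH (15 mol %), 3 (1.5 equiv), CH2Cl2, −78 → −60 °C; Et3N quench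
Reagents that add atoms: none besides reactants 3 and 8 (all atoms of both are retained)
Why: Proposed new method: the cationic oxazaborolidinium binds the ynone carbonyl, lowers its LUMO and shields one face, so the furan adds in an asynchronous [4+2] (unsubstituted furan C5 to the Br-bearing β-carbon, octyl-bearing C2 to the acyl-bearing α-carbon) that fixes both bridgeheads (1S,4R) at once while the thermal background is frozen out; the closest known reaction types are the thermal, highly "ortho"-regioselective Diels–Alder reaction of 2-alkylfurans with 3-halopropiolates and oxazaborolidinium-catalysed enantioselective Diels–Alder reactions of acetylenic ketones and of furans, and the catalyst antipode is chosen after the sense of induction is assigned (Br anomalous-dispersion X-ray or correlation at 14).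

**Step 5**
Reactants: 9
Product: 10 1-[(1S,4R)-3-bromo-1-octyl-7-oxabicyclo[2.2.1]hept-2-en-2-yl]-2-methoxyethan-1-one
Conditions: KO2CN=NCO2K, AcOH (slow addition), CH2Cl2/MeOH, 0 °C
Reagents that add atoms: none
Why: Diimide reduction (concerted syn H2 transfer) is fastest at the strained, unhindered disubstituted C=C and ignores the tetrasubstituted bromoenone and the C–Br bond that H2/Pd would cleave; saturating this olefin also blocks acid-induced aromatisation, and both stereocentres are untouched.

**Step 6**
Reactants: 10; 11 N-methoxyacetamide
Product: 12 N-methoxy-N-[(1R,4S)-3-(methoxyacetyl)-4-octyl-7-oxabicyclo[2.2.1]hept-2-en-2-yl]acetamide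
Conditions: 11, NaH, THF, 0 °C; then 10, 0 °C → rt
Reagents that add atoms: N-methoxyacetamide (11), CC(=O)NOC
Why: Vinylic nucleophilic substitution by conjugate addition–elimination (as known for alkoxides on 3-halo-7-oxanorbornene-2-carbonyl compounds): the α-effect amide anion attacks the Br-bearing β-carbon of the strained enone and bromide leaves from the enolate, forming N1–C8a without touching the bridgeheads.

**Step 7**
Reactants: 12
Product: 13 (5S,8R)-1,3-dimethoxy-2-methyl-5-octyl-5,6,7,8-tetrahydro-5,8-epoxyquinolin-4(1H)-one
Conditions: KOt-Bu, THF, 0 °C → rt (can be telescoped with Step 6)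
Reagents that add atoms: none
Why: Camps-type cyclisation: the more acidic α-methoxy ketone CH2 (C3) enolises and attacks the activated N-methoxy-N-vinyl acetamide carbonyl (C2) in a six-membered aldol, and loss of water is driven by 4-pyridone aromaticity; the bulky base avoids deacetylation, and the ether bridge has no acidic β-hydrogen and survives.

**Step 8**
Reactants: 13
Product: 14 (5S,8R)-8-hydroxy-1,3-dimethoxy-2-methyl-5-octyl-5,6,7,8-tetrahydroquinolin-4(1H)-one (cis)
Conditions: Et3SiH (5 equiv), TFA, CH2Cl2, −20 → 0 °C; NaHCO3/MeOH work-up
Reagents that add atoms: none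
Why: Ionic hydrogenation (SN1-type reductive ether cleavage): only the tertiary C5–O bond ionises, because that cation is a vinylogous iminium stabilised through C4a by the ring nitrogen whereas a C8 cation on electron-poor C8a is not, and Et3SiH then attacks C5 pseudo-axially from the face opposite the pseudo-axial C8–O group (held axial by peri strain with N–OMe), putting H-5 anti to O-8 so that octyl is cis to OH (5S) with C8 (R) untouched; any E1 olefin re-protonates to the same cation.

**Step 9**
Reactants: 14; 15 iodomethane
Product: 16 waltherione K, (5S,8R)-1,3,8-trimethoxy-2-methyl-5-octyl-5,6,7,8-tetrahydroquinolin-4(1H)-one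
Conditions: MeI, Ag2O, 4 Å MS, CH2Cl2, rt → 40 °C, dark
Reagents that add atoms: iodomethane (15), CI
Why: Purdie (Ag2O/MeI) Williamson-type O-methylation of the secondary alcohol under near-neutral conditions avoids deprotonating the vinylogously acidic 2-CH3 or eliminating formaldehyde from N–OMe; no bond to C5 or C8 is broken, so (5S,8R) is retained.

## Compound list
| No. | Name | SMILES | Role |
|---|---|---|---|
| 1 | furan | c1ccoc1 | starting material |
| 2 | 1-bromooctane | CCCCCCCCBr | starting material |
| 3 | 2-octylfuran | CCCCCCCCc1ccco1 | intermediate |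
| 4 | ethynyltrimethylsilane | C#C[Si](C)(C)C | starting material |
| 5 | N,2-dimethoxy-N-methylacetamide | COCC(=O)N(C)OC | starting material |
| 6 | 1-methoxy-4-(trimethylsilyl)but-3-yn-2-one | COCC(=O)C#C[Si](C)(C)C | intermediate |
| 7 | N-bromosuccinimide | O=C1CCC(=O)N1Br | starting material (reagent) |
| 8 | 4-bromo-1-methoxybut-3-yn-2-one | COCC(=O)C#CBr | intermediate |
| 9 | (1S,4R)-bromo-oxanorbornadienyl methoxymethyl ketone | CCCCCCCC[C@@]12C=C[C@@H](O1)C(Br)=C2C(=O)COC | intermediate |
| 10 | (1S,4R)-bromo-oxanorbornenyl methoxymethyl ketone | CCCCCCCC[C@@]12CC[C@@H](O1)C(Br)=C2C(=O)COC | intermediate |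
| 11 | N-methoxyacetamide | CC(=O)NOC | starting material |
| 12 | (1R,4S)-N-methoxy-N-vinyl acetamide (enamide) | CCCCCCCC[C@@]12CC[C@@H](O1)C(N(OC)C(C)=O)=C2C(=O)COC | intermediate |
| 13 | (5S,8R)-5,8-epoxy-bridged N-methoxy-4-pyridone | CCCCCCCC[C@@]12CC[C@@H](O1)c3c2c(=O)c(OC)c(C)n3OC | intermediate |
| 14 | (5S,8R)-cis-8-hydroxy compound | CCCCCCCC[C@H]1CC[C@@H](O)c2c1c(=O)c(OC)c(C)n2OC | intermediate |
| 15 | iodomethane | CI | starting material (reagent) |
| 16 | waltherione K | CCCCCCCC[C@H]1CC[C@@H](OC)c2c1c(=O)c(OC)c(C)n2OC | target |

## Step count and risks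
Total steps: 9. Longest linear sequence: 8 (Steps 2–9), or 7 if Steps 6 and 7 are telescoped.

The three steps most likely to fail:

1. **Step 4.**
   - Risks: Friedel–Crafts-type hydroarylation of the furan instead of cycloaddition, acid-induced aromatisation of 9, or low ee.
   - Fallback: make the stereochemistry independent of the cycloaddition.
     1. Run the Diels–Alder reaction thermally (racemic), skip Step 5, and carry the diene through Steps 6–7.
     2. Isomerise with acid to the achiral 8-hydroxy-5-octyl-N-methoxyquinolone.
     3. Oxidise with PhI(OAc)2/MeOH to the 5-methoxy-5-octyl-8-oxo para-quinol ether, then saturate C6=C7 with CuH.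
     4. Set C8 (R) by Ru–TsDPEN transfer hydrogenation and O-methylate.
     5. Finish with the same Et3SiH/TFA reduction, which now ionises C5–OMe. The sequence is enantioconvergent.
2. **Step 8.**
   - Risks: modest facial selectivity, slow ionisation once the pyridone oxygen is protonated, or elimination and aromatisation.
   - Fallback: switch from substrate control to catalyst control. Open 13 by E1 (catalytic acid, no silane) to the 5-octyl-7,8-dihydro olefin, methylate O8, and hydrogenate the trisubstituted C5=C6 bond with a chiral Ir–P,N catalyst under N–O-tolerant homogeneous conditions.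
3. **Steps 6/7.**
   - Risks: O- rather than N-attack of the ambident hydroxamate, deacetylation, or the 2-pyridone Camps mode.
   - Fallback: build the oxygen heterocycle first. Convert 10 (NaOMe, then H3O+) into the β-diketone, C-acetylate C3 to the triketone, and cyclodehydrate to the fused 3-methoxy-2-methyl-4-pyrone. Then exchange the ring O for N–OMe with MeONH2·HCl (pyrone → pyridone ring-opening/ring-closure).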